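## Retrosynthetic overview

1. The two formyl groups come last, by Rieche formylation of the debenzylated resorcinol core 29; before that, the carbinol left by the key step is removed by Barton–McCombie deoxygenation.
2. Key disconnection (step 15): at the quaternary ether carbon shared by the cyclohexane, cyclopentane and oxepane rings, both the aryl C–O bond and the bond to the adjacent cyclopentane CH2 are cut. The enabling feature is that this carbon can be a ring ketone whose neighbouring ring-fusion CH carries the quaternary methyl carbon with an ethynyl group (the future CH2–CH2 bridge) and the ArCH(i-Bu) arm with a free ortho-OH. The ketone, alkyne and phenol can then form a mixed aryl ketal of a 2-methyleneoxolane (oxepane closed), and an O-to-C Ferrier-type shift closes the cyclopentane.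
3. Alkynyl ketone 23 comes from cyclopentenone 21 by Eschenmoser–Tanabe fragmentation. The cyclopentenone is a temporary ring: its rigid α'-enolate is alkylated by an o-quinone methide, which sets the quaternary methyl carbon and the benzylic carbon.
4. Enone 14 comes from (1R,3S,6S)-caran-4-one 7 (Michael addition to 2-nitrobut-2-ene, Nef, aldol). Ketone 7 comes from (S)-carvone: the isopropenyl group becomes the gem-dimethylcyclopropane and the carbonyl is transposed (Wharton).
5. Ring order: cyclohexane (carvone) → cyclopropane (step 2) → temporary cyclopentenone (step 9, reopened in step 14) → oxepane and cyclopentane together (step 15). The arene enters intact in step 12.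

Key step: step 15

Remark: stereocentres that are removed again later (the side-chain CH in 10–14, the carbinol and epoxide carbons in 12, 13, 22, 26, 27) are carried as mixtures and left undefined in the SMILES.

## Route

Step 1
Reactants: 1 (S)-(+)-carvone
Product: 2 (5S)-5-(2-chloropropan-2-yl)-2-methylcyclohex-2-en-1-one
Conditions: HCl (g), AcOH, 0 °C
Reagents that add atoms: hydrogen chloride, Cl
Why: Markovnikov hydrochlorination of the isopropenyl group (the enone C=C is inert) should give the tertiary chloride without touching the ring stereocentre.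

Step 2
Reactants: 2 (5S)-5-(2-chloropropan-2-yl)-2-methylcyclohex-2-en-1-one
Product: 3 (1R,6S)-3,7,7-trimethylbicyclo[4.1.0]hept-3-en-2-one
Conditions: KOH, MeOH, 0 °C
Reagents that add atoms: none
Why: Intramolecular enolate alkylation (3-exo-tet) of the α'-enolate on the tertiary chloride should close the cyclopropane, with the cis ring fusion enforced and the new ring carbon following from the carvone centre.

Step 3
Reactants: 3 (1R,6S)-3,7,7-trimethylbicyclo[4.1.0]hept-3-en-2-one
Product: 4 3,4-epoxide of 3, oxirane oxygen trans to the CMe2 bridge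
Conditions: H2O2 (30% aq.), NaOH (cat.), MeOH, −10 → 0 °C
Reagents that add atoms: hydrogen peroxide, OO
Why: Weitz–Scheffer epoxidation, in which hydroperoxide should add to the β-carbon from the face opposite the gem-dimethylcyclopropane.

Step 4
Reactants: 4 3,4-epoxide of 3
Product: 5 (1R,4S,6S)-3,7,7-trimethylbicyclo[4.1.0]hept-2-en-4-ol
Conditions: N2H4·H2O, AcOH (cat.), MeOH, 0 °C → rt
Reagents that add atoms: none
Why: Wharton transposition (hydrazone, epoxide opening, loss of N2) should move the oxygen to the former β-carbon with its C–O bond retained (OH trans to the cyclopropane) and remove the old carbonyl oxygen.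

Step 5
Reactants: 5 (1R,4S,6S)-3,7,7-trimethylbicyclo[4.1.0]hept-2-en-4-ol
Product: 6 (1R,3S,4S,6S)-3,7,7-trimethylbicyclo[4.1.0]heptan-4-ol
Conditions: H2 (1 atm), [Ir(cod)(PCy3)(py)]PF6 (2 mol %), CH2Cl2, 0 °C → rt
Reagents that add atoms: none
Why: Hydroxyl-directed homogeneous hydrogenation should deliver hydrogen from the OH face, which is also the face opposite the cyclopropane, placing the methyl group cis to the cyclopropane.

Step 6
Reactants: 6 (1R,3S,4S,6S)-3,7,7-trimethylbicyclo[4.1.0]heptan-4-ol
Product: 7 (1R,3S,6S)-3,7,7-trimethylbicyclo[4.1.0]heptan-4-one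
Conditions: Dess–Martin periodinane, CH2Cl2, 0 °C; aq. NaHCO3/Na2S2O3 work-up
Reagents that add atoms: none
Why: A neutral alcohol oxidation should give the ketone without epimerising the α-methyl centre, which is the less stable epimer.

Step 7
Reactants: 8 3-nitrobutan-2-ol
Product: 9 2-nitrobut-2-ene
Conditions: MsCl, Et3N, CH2Cl2, 0 °C
Reagents that add atoms: none
Why: Mesylation and E1cB elimination of a β-nitro alcohol is the standard route to the nitroalkene.

Step 8
Reactants: 7 (1R,3S,6S)-3,7,7-trimethylbicyclo[4.1.0]heptan-4-one; 9 2-nitrobut-2-ene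
Product: 11 5-(3-oxobutan-2-yl)caran-4-one, side chain trans to the cyclopropane, via lithium nitronate 10 (not isolated)
Conditions: LiN(i-Pr)2, THF, −78 °C; 9, −78 °C; then poured into 2 M H2SO4, 0 °C
Reagents that add atoms: water, O
Why: Kinetic deprotonation at the CH2 side, Michael addition of the enolate to the nitroalkene on the face opposite the cyclopropane, and Nef hydrolysis of the nitronate should give the 1,4-diketone.

Step 9
Reactants: 11 5-(3-oxobutan-2-yl)caran-4-one
Product: 14 tricyclic cyclopentenone (temporary ring), via aldol 12 (not isolated), via trifluoroacetate 13 (not isolated)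
Conditions: LiN(i-Pr)2, THF, −78 °C; (CF3CO)2O, −78 → 0 °C; DBU, 0 °C → rt
Reagents that add atoms: none
Why: Intramolecular aldol addition of the kinetic methyl-ketone enolate to the ring carbonyl followed by acylation and E1cB dehydration should give the cyclopentenone under conditions that never equilibrate the α-methyl ketone centre.

Step 10
Reactants: 15 2,4,6-trihydroxybenzaldehyde
Product: 16 2,4-bis(benzyloxy)-6-hydroxybenzaldehyde
Conditions: BnBr (2.1 equiv), K2CO3, acetone, 50 °C
Reagents that add atoms: benzyl bromide, BrCc1ccccc1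
Why: Williamson etherification should stop at the dibenzyl ether because the last hydroxyl is hydrogen-bonded to the aldehyde.

Step 11
Reactants: 16 2,4-bis(benzyloxy)-6-hydroxybenzaldehyde
Product: 17 3,5-bis(benzyloxy)-2-formylphenyl tert-butyl carbonate
Conditions: Boc2O, i-Pr2NEt, DMAP (cat.), CH2Cl2, 0 °C → rt
Reagents that add atoms: di-tert-butyl dicarbonate, CC(C)(C)OC(=O)OC(=O)OC(C)(C)C
Why: O-acylation of the phenol installs the carbonate that later serves as the internal leaving group for o-quinone methide formation.

Step 12
Reactants: 14 tricyclic cyclopentenone; 17 3,5-bis(benzyloxy)-2-formylphenyl tert-butyl carbonate; 18 isobutylmagnesium bromide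
Product: 21 α'-alkylated cyclopentenone with free phenol, via magnesium alkoxide 19 (not isolated), via o-quinone methide 20 (not isolated)
Conditions: 17, i-BuMgBr (18), THF, −78 °C; added to 14/LiN(i-Pr)2 (THF, −78 °C); −78 → 0 °C; aq. NH4Cl
Reagents that add atoms: none
Why: Michael addition of the kinetic α'-enolate to the o-quinone methide (generated from 19 by Boc transfer and β-elimination) should occur on the enolate face opposite the cyclohexane bond at the adjacent ring-fusion carbon, in a compact arrangement with the arene over the five-membered ring and the isobutyl group outside, which sets the quaternary and the benzylic stereocentres.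

Step 13
Reactants: 21 α'-alkylated cyclopentenone
Product: 22 α,β-epoxy ketone of 21
Conditions: H2O2 (30% aq.), NaOH, MeOH–THF, 0 °C → rt
Reagents that add atoms: hydrogen peroxide, OO
Why: Weitz–Scheffer epoxidation of the enone; the epoxide configuration is irrelevant because both carbons lose it in the next step.

Step 14
Reactants: 22 α,β-epoxy ketone
Product: 23 alkynyl ketone with free phenol
Conditions: TsNHNH2, AcOH–CH2Cl2 (1:1), −20 °C → rt
Reagents that add atoms: none
Why: Eschenmoser–Tanabe fragmentation of the epoxy tosylhydrazone should reopen the temporary ring to the cyclohexanone and a terminal alkyne on the quaternary carbon, leaving all stereocentres untouched.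

Step 15
Reactants: 23 alkynyl ketone with free phenol
Product: 26 bridged hexacyclic carbinol (dibenzyl ether), via ketal enol ether 24 (not isolated), via ketone 25 (not isolated)
Conditions: (Ph3P)AuNTf2 (5 mol %), CH2Cl2, 4 Å molecular sieves, 0 °C → rt; then toluene, i-Bu3Al (4 equiv), −78 → 0 °C; aq. potassium sodium tartrate
Reagents that add atoms: none
Why: Proposed new method: (Ph3P)AuNTf2 activates the alkyne, the ketone oxygen adds 5-exo-dig (carbonyl participation, as in gold-catalysed hydration of γ-alkynyl ketones) and the phenol captures the resulting oxocarbenium carbon 7-exo-trig, so that the oxepane is closed as the mixed aryl ketal 24 carrying an exocyclic enol ether. i-Bu3Al then ionises the ketal C–O bond on the enol-ether side and the aluminium enolate returns through its CH2 carbon to the aryloxy-stabilised oxocarbenium carbon (5-enolendo-exo-trig aldol-type closure), which forms the ring-closing C–CH2 bond of the cyclopentane; this O-to-C shift is the Petasis–Ferrier rearrangement of enol acetals, and its i-Bu3Al variant with retention of the exocyclic alkoxy group is known for 5-enopyranosides but not for a 2-methyleneoxolane aryl ketal. The only new stereocentre that survives, the quaternary aryl ether carbon, is fixed by the quaternary methyl carbon, from which both the aryl ether bridge and the two-carbon enolate arm start, so that the bicyclo[4.2.1] core can close in one sense only. Ketone 25, a β-aryloxy ketone open to retro-oxa-Michael cleavage, is not isolated but reduced in the flask by β-hydride transfer from i-Bu3Al to carbinol 26 (either epimer serves). The step needs attack of the carbonyl oxygen rather than the phenol on the gold–alkyne complex, secured by the faster five-membered closure of the more Lewis-basic carbonyl oxygen, and ionisation of the enol-ether rather than the aryl C–O bond, secured because only the enolate pathway ends in an irreversible C–C bond while loss of aryloxide is reversible.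

Step 16
Reactants: 26 bridged carbinol
Product: 27 S-methyl xanthate of 26
Conditions: NaH, CS2, THF, 0 °C → rt; then MeI
Reagents that add atoms: carbon disulfide, S=C=S; iodomethane, CI
Why: Xanthate formation from the secondary alkoxide prepares the radical deoxygenation.

Step 17
Reactants: 27 S-methyl xanthate
Product: 28 deoxygenated bridged core (dibenzyl ether)
Conditions: Bu3SnH, AIBN (cat.), toluene, 110 °C
Reagents that add atoms: none
Why: Barton–McCombie deoxygenation should remove the auxiliary oxygen; the radical is γ to the aryl ether oxygen, so no β-elimination is possible.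

Step 18
Reactants: 28 deoxygenated bridged core (dibenzyl ether)
Product: 29 bridged core resorcinol
Conditions: H2 (1 atm), Pd/C (10%), EtOAc–EtOH, rt
Reagents that add atoms: none
Why: Hydrogenolysis of the two benzyl aryl ethers; the isolated cyclopropane and the tertiary alkyl aryl ether should survive.

Step 19
Reactants: 29 bridged core resorcinol
Product: 30 target CNP0202714.1
Conditions: Cl2CHOCH3 (5 equiv), TiCl4, CH2Cl2, −78 → 0 °C; then H2O
Reagents that add atoms: dichloromethyl methyl ether, COC(Cl)Cl; water, O
Why: Twofold Rieche formylation should occur at the two free ring positions, each flanked by two oxygen substituents, under conditions that chroman-type tertiary aryl ethers tolerate.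

## Compound list

1 | (S)-(+)-carvone, (5S)-2-methyl-5-(prop-1-en-2-yl)cyclohex-2-en-1-one | CC1=CC[C@@H](CC1=O)C(C)=C | starting material
2 | (5S)-5-(2-chloropropan-2-yl)-2-methylcyclohex-2-en-1-one | CC1=CC[C@@H](CC1=O)C(C)(C)Cl | intermediate
3 | (1R,6S)-3,7,7-trimethylbicyclo[4.1.0]hept-3-en-2-one | O=C1C(C)=CC[C@H]2[C@@H]1C2(C)C | intermediate
4 | 3,4-epoxy-3,7,7-trimethylbicyclo[4.1.0]heptan-2-one, oxirane oxygen trans to the CMe2 bridge | O=C1[C@@]2(C)O[C@H]2C[C@H]3[C@@H]1C3(C)C | intermediate
5 | (1R,4S,6S)-3,7,7-trimethylbicyclo[4.1.0]hept-2-en-4-ol | O[C@H]1C[C@H]2[C@@H](C=C1C)C2(C)C | intermediate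
6 | (1R,3S,4S,6S)-3,7,7-trimethylbicyclo[4.1.0]heptan-4-ol | O[C@H]1C[C@H]2[C@@H](C[C@@H]1C)C2(C)C | intermediate
7 | (1R,3S,6S)-3,7,7-trimethylbicyclo[4.1.0]heptan-4-one | O=C1C[C@H]2[C@@H](C[C@@H]1C)C2(C)C | intermediate
8 | 3-nitrobutan-2-ol (mixture of isomers) | CC(O)C(C)[N+](=O)[O-] | starting material
9 | 2-nitrobut-2-ene | CC=C(C)[N+](=O)[O-] | intermediate
10 | lithium nitronate of 5-(3-nitrobutan-2-yl)caran-4-one | O=C1[C@@H](C(C)C(C)=[N+]([O-])[O-])[C@H]2[C@@H](C[C@@H]1C)C2(C)C.[Li+] | intermediate
11 | 3,7,7-trimethyl-5-(3-oxobutan-2-yl)bicyclo[4.1.0]heptan-4-one, side chain trans to the cyclopropane | O=C1[C@@H](C(C)C(C)=O)[C@H]2[C@@H](C[C@@H]1C)C2(C)C | intermediate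
12 | tricyclic aldol: 3-hydroxycyclopentanone fused to the carane ring, tertiary OH on the former ketone carbon | O=C1CC2(O)[C@@H](C)C[C@@H]3[C@H]([C@@H]2C1C)C3(C)C | intermediate
13 | trifluoroacetate of aldol 12 | O=C1CC2(OC(=O)C(F)(F)F)[C@@H](C)C[C@@H]3[C@H]([C@@H]2C1C)C3(C)C | intermediate
14 | tricyclic cyclopentenone: 5-methylcyclopent-2-enone fused at its 3,4-bond to the carane ring | O=C1C=C2[C@@H](C)C[C@@H]3[C@H]([C@@H]2C1C)C3(C)C | intermediate
15 | 2,4,6-trihydroxybenzaldehyde | O=Cc1c(O)cc(O)cc1O | starting material
16 | 2,4-bis(benzyloxy)-6-hydroxybenzaldehyde | O=Cc1c(O)cc(OCc2ccccc2)cc1OCc1ccccc1 | intermediate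
17 | 3,5-bis(benzyloxy)-2-formylphenyl tert-butyl carbonate | O=Cc1c(OC(=O)OC(C)(C)C)cc(OCc2ccccc2)cc1OCc1ccccc1 | intermediate
18 | isobutylmagnesium bromide | CC(C)C[Mg]Br | starting material
19 | bromomagnesium alkoxide from addition of 18 to 17 | CC(C)CC(O[Mg]Br)c1c(OC(=O)OC(C)(C)C)cc(OCc2ccccc2)cc1OCc1ccccc1 | intermediate
20 | (E)-3,5-bis(benzyloxy)-6-(3-methylbutylidene)cyclohexa-2,4-dien-1-one (o-quinone methide) | CC(C)C/C=C1/C(=O)C=C(OCc2ccccc2)C=C1OCc1ccccc1 | intermediate
21 | cyclopentenone 14 carrying at its α'-carbon a methyl group and the 1-[2,4-bis(benzyloxy)-6-hydroxyphenyl]-3-methylbutyl group (aryl-alkyl group anti, methyl syn to the cyclohexane bond at the adjacent ring-fusion CH) | CC(C)C[C@@H](c1c(OCc2ccccc2)cc(OCc2ccccc2)cc1O)[C@@]1(C)C(=O)C=C2[C@@H](C)C[C@@H]3[C@H]([C@H]12)C3(C)C | intermediate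
22 | α,β-epoxy ketone of 21 | CC(C)C[C@@H](c1c(OCc2ccccc2)cc(OCc2ccccc2)cc1O)[C@@]1(C)C(=O)C2OC23[C@@H](C)C[C@@H]4[C@H]([C@H]13)C4(C)C | intermediate
23 | caran-4-one 7 carrying at C5 (trans to the cyclopropane) the quaternary carbon C(CH3)(C≡CH)[CH(i-Bu)Ar], Ar = 2,4-bis(benzyloxy)-6-hydroxyphenyl | CC(C)C[C@@H](c1c(OCc2ccccc2)cc(OCc2ccccc2)cc1O)[C@@](C)(C#C)[C@@H]1C(=O)[C@@H](C)C[C@@H]2[C@H]1C2(C)C | intermediate
24 | bridged mixed aryl ketal: oxepane closed, 2-methyleneoxolane in place of the cyclopentane | CC(C)C[C@H]1c2c(OCc4ccccc4)cc(OCc4ccccc4)cc2O[C@]23OC(=C)[C@@]1(C)[C@H]2[C@H]1[C@@H](C[C@@H]3C)C1(C)C | intermediate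
25 | bridged β-aryloxy cyclopentanone (C=O next to the quaternary methyl carbon) | CC(C)C[C@H]1c2c(OCc4ccccc4)cc(OCc4ccccc4)cc2O[C@]23CC(=O)[C@@]1(C)[C@H]2[C@H]1[C@@H](C[C@@H]3C)C1(C)C | intermediate
26 | bridged carbinol (OH on the cyclopentane CH next to the quaternary methyl carbon) | CC(C)C[C@H]1c2c(OCc4ccccc4)cc(OCc4ccccc4)cc2O[C@]23CC(O)[C@@]1(C)[C@H]2[C@H]1[C@@H](C[C@@H]3C)C1(C)C | intermediate
27 | O-alkyl S-methyl xanthate of 26 | CC(C)C[C@H]1c2c(OCc4ccccc4)cc(OCc4ccccc4)cc2O[C@]23CC(OC(=S)SC)[C@@]1(C)[C@H]2[C@H]1[C@@H](C[C@@H]3C)C1(C)C | intermediate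
28 | deoxygenated bridged core, 2,4-di-O-benzyl ether | CC(C)C[C@H]1c2c(OCc4ccccc4)cc(OCc4ccccc4)cc2O[C@]23CC[C@@]1(C)[C@H]2[C@H]1[C@@H](C[C@@H]3C)C1(C)C | intermediate
29 | bridged core resorcinol (target without the two formyl groups) | CC(C)C[C@H]1c2c(O)cc(O)cc2O[C@]23CC[C@@]1(C)[C@H]2[C@H]1[C@@H](C[C@@H]3C)C1(C)C | intermediate
30 | CNP0202714.1 | CC(C)C[C@H]1c2c(O)c(C=O)c(O)c(C=O)c2O[C@]23CC[C@@]1(C)[C@H]2[C@H]1[C@@H](C[C@@H]3C)C1(C)C | target

## Step count and risks

Total step count: 19. Longest linear sequence: 16 steps (steps 1–6, 8, 9, 12–19).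

Step 15 (Proposed new method) is the most likely to fail. The gold-activated alkyne may be attacked by the phenol oxygen instead of the ketone oxygen, or the ketal may be reduced by i-Bu3Al before the C–C bond forms. The fallback uses known reactions, sets out from 21 and returns at 26. Luche reduction of 21 (NaBH4, CeCl3·7H2O, MeOH, −78 °C) should give the allylic alcohol F1. Phenylselenoetherification (PhSeCl, CH2Cl2, −78 °C, then i-Pr2NEt) should close the oxepane, the phenol opening the seleniranium ion at the tertiary alkene carbon, to give the hydroxy selenide F2. Bu3SnH/AIBN (toluene, 80 °C) then removes selenium and delivers 26. In this fallback the cyclopentane stems from the aldol of step 9, and steps 13–15 are left out.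

Step 12 is the second risk. C-alkylation may take place on the wrong face of the o-quinone methide (epimer at the benzylic carbon), or deprotonation may occur at the γ-position. The fallback sets out from 14 and returns at 21, building the benzylic centre in the opposite order. Aldol addition of the lithium enolate of 14 to aldehyde 17 (THF, −78 °C), followed by Boc transfer and β-elimination on warming, should give the cyclopentenone-substituted o-quinone methide F3. i-BuMgBr (18) with CuBr·SMe2 (cat.) then adds to the methide carbon, so that the benzylic configuration is set by approach of the nucleophile past the adjacent quaternary carbon and not by the enolate face.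

Step 5 is the third risk. Hydrogen may be delivered to the wrong face, or the acidic iridium hydride may isomerise or open the vinylcyclopropane. The fallback sets out from 5 and returns at 7. MnO2 oxidation (CH2Cl2, rt) should give the enone (1R,6S)-3,7,7-trimethylbicyclo[4.1.0]hept-2-en-4-one F4. Conjugate reduction with LiBH(s-Bu)3 (THF, −78 °C) and kinetic protonation of the resulting enolate with 2,6-di-tert-butylphenol, from the face opposite the cyclopropane, should give 7.

Further compounds
F1 | step 15 | allylic alcohol from 1,2-reduction of 21 | CC(C)C[C@@H](c1c(OCc2ccccc2)cc(OCc2ccccc2)cc1O)[C@@]1(C)C(O)C=C2[C@@H](C)C[C@@H]3[C@H]([C@H]12)C3(C)C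
F2 | step 15 | bridged hydroxy selenide (PhSe on the cyclopentane CH next to the ether carbon) | CC(C)C[C@H]1c2c(OCc4ccccc4)cc(OCc4ccccc4)cc2O[C@]23C([Se]c4ccccc4)C(O)[C@@]1(C)[C@H]2[C@H]1[C@@H](C[C@@H]3C)C1(C)C
F3 | step 12 | o-quinone methide carrying cyclopentenone 14 at the methide carbon | O=C1C=C(OCc2ccccc2)C=C(OCc2ccccc2)C1=C[C@@]1(C)C(=O)C=C2[C@@H](C)C[C@@H]3[C@H]([C@H]12)C3(C)C
F4 | step 5 | (1R,6S)-3,7,7-trimethylbicyclo[4.1.0]hept-2-en-4-one | O=C1C[C@H]2[C@@H](C=C1C)C2(C)C
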